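The runs stem from a simulated flask for an exercise; scatter was added.

**Counting turnovers.** Ash, the flask asked about, holds 100 substrate and 130 partner per free catalyst, so a full run takes 100 turnovers, and the charge of partner exceeds that count by 30.0. Larch has the same substrate and partner with twice the catalyst.

| flask | substrate | partner | free catalyst | remark |
|---|---|---|---|---|
| ash | 20 mM | 1.3 equiv | 1 mol% | the very flask that is asked about, followed so far |
| larch | 20 mM | 1.3 equiv | 2 mol% | run made earlier |
| flask | 20 mM | 1.30 equiv | 1 mol% |  |

ash run (percent of the substrate charged)

| time / s | product / % | substrate / % |
|---|---|---|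
| 12.0 | 59 | 38 |
| 25.0 | 81 | 12 |
| 40.0 | 94 | 3 |
| 50.0 | 92 | 3 |
| 60.0 | 96 | 4 |
| 80.0 | 101 | 3 |

larch run (percent of the substrate charged)

| time / min | product / % | substrate / % |
|---|---|---|
| 0.417 | 99 | 0 |
| 0.667 | 102 | 0 |
| 1.00 | 101 | 0 |
| 1.50 | 101 | 1 |
| 2.50 | 98 | 0 |
| 4.00 | 103 | 0 |
| 6.00 | 100 | 0 |

(each reading ± 2 percentage points)

* apparent order in partner when 50 % of the substrate are converted (percent change of the rate of making product for one percent more partner charged)

- no earlier run changes the charge of partner; that part of a forecast is a guess

**Bench rule.** Exponential substrate decay is commonly read as pseudo-first-order, with partner outside the rate. Ash fits this reading: ln(charge/substrate)/t gives 0.0806 /s at 12.0 s and 0.0877 /s at 40.0 s.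

**Its border.** The rule needs partner nearly constant. After 50.0 turnovers, however, the count leaves 80.0 partner per catalyst, 61.5 % of the charge. Ash substrate also stays near 3 % from 40.0 s to 80.0 s, while larch reads 0 % at its last point. A stop where the count still shows partner in excess suggests a side loss of partner, which the count sets aside.

**Leverage.** Charge over what the count leaves gives 1.62. This is the leverage, by the count the percent change of partner present at 50 % conversion for one percent more partner charged. If the rate is first order in partner present, the apparent order equals the leverage, so this reckoning commits to about 1.62.

**The forecast.** The forecast differs, giving 0.05 from a rate “essentially zero order in partner”.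

**The flask.** The simulation gives 1.5, just below the leverage of 1.62.

    catalyst intermediate B → free catalyst + product (k = 34.0 /s)
    substrate + free catalyst → catalyst intermediate A (k = 3000 /M/s)
    partner → decomposed reagent (k = 0.0230 /s)
    partner + catalyst intermediate A ⇌ catalyst intermediate B (K = 120 /M, k = 470 /M/s)

At 50 % conversion, 75.4 % of the flask's catalyst is catalyst intermediate A, the resting state, against 11.5 % as catalyst intermediate B and 13.1 % as free catalyst. By its step to free catalyst and product alone, catalyst intermediate B has a half-life of 3.40 × 10⁻⁴ min, while partner, by its forward step with catalyst intermediate A alone, has a half-life of 0.16 min at 0.143 min.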